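A direct plan would hydroborate octadec-1-ene A1 with 9-borabicyclo[3.3.1]nonane A2 to B-octadecyl-9-BBN A3 and would couple A3 with benzyl 4-bromobutanoate A4 in an alkyl–alkyl Suzuki–Miyaura reaction (Pd(OAc)2, tricyclohexylphosphine) that would form the C4–C5 bond. Its weakest steps would be:
- the hydroboration of A1, which would consume a full equivalent of the air-sensitive borane A2 and would leave boron residues to be removed from a waxy product;
- the oxidative addition of zerovalent palladium to the unactivated primary C–Br bond of A4, which would depend on an oxygen-sensitive phosphine and would compete with β-hydride elimination;
- the base-promoted transmetalation of A3, whose hydroxide could also hydrolyse the benzyl ester.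

The route rests instead on the C3–C4 bond and cuts it so that both fragments are carboxylic acids: icosanoic acid would supply C4–C22 as a nonadecyl radical, and succinic acid monobenzyl ester would supply C1–C3 with the benzyl ester already in place. A mixed Kolbe electrolysis at platinum would expel both carboxyl groups as CO2 and join the two primary radicals in one operation. The step exploits the unbranched, stereocentre-free C21 alkyl chain that carries nothing but one terminal ester: neither radical is prone to rearrange, cyclise or be oxidised further. No borane, alkyl halide, palladium or phosphine would be needed; the only stoichiometric reagent is electric current.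

Key step: step 1

Remark: atoms are numbered along the acyl chain from the ester carbonyl (C1) to the terminal methyl (C22). The target has no stereocentre, and both acids 1 and 2 are taken as catalogue compounds.

Step 1
Reactants: 1 icosanoic acid (arachidic acid); 2 4-(benzyloxy)-4-oxobutanoic acid (succinic acid monobenzyl ester)
Product: 3 benzyl docosanoate
Conditions: 1 (1.0 equiv), 2 (4.0 equiv), KOH (0.25 equiv, 5 % of all CO2H), MeOH/pyridine 4:1, Pt foil anode and cathode, undivided cell, constant current 0.25 A cm−2, 50 °C, ca. 1.2 F per mol CO2H, polarity reversed every 30 s, stopped while the electrolyte is still weakly acidic; filtration through basic Al2O3, then silica (hexane to hexane/EtOAc)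
Reagents that add atoms: none
Why: Mixed (crossed) Kolbe electrolysis: at a smooth platinum anode under high current density the carboxylates of 1 and 2 are each oxidised by one electron, the acyloxy radicals lose CO2 at once, and the nonadecyl and 2-(benzyloxycarbonyl)ethyl radicals that crowd the anode layer combine to form the C3–C4 bond. The closest known reaction type is the classical anodic two-carbon chain extension of a fatty acid with a succinic half-ester, from which this step differs only in the alcohol part of the ester. No ring is closed and no stereocentre is formed. The step needs cross-coupling ahead of homo-coupling and the radical pathway ahead of the carbocation (Hofer–Moest) pathway: the fourfold excess of 2 should channel most nonadecyl radicals into 3, and both radicals are primary and carry no α-donor, so they should resist further oxidation at platinum. The benzyl ester should survive because the carboxylate film screens the arene from the anode, the preferred Z conformation of the ester points the O-benzyl group away from the radical carbon so that no hydrogen shift is expected, and an electrolyte that always holds free acid contains no methoxide for ester exchange. The two symmetrical by-products, a C38 alkane and a diester, differ from the monoester 3 in polarity and should separate on silica, while periodic polarity reversal should keep waxy deposits off the electrodes.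

**Compound list**
1 | icosanoic acid (arachidic acid) | CCCCCCCCCCCCCCCCCCCC(=O)O | starting material
2 | 4-(benzyloxy)-4-oxobutanoic acid (succinic acid monobenzyl ester) | OC(=O)CCC(=O)OCc1ccccc1 | starting material
3 | benzyl docosanoate | CCCCCCCCCCCCCCCCCCCCCC(=O)OCc1ccccc1 | target

Total step count: 1
Longest linear sequence: 1 step

Steps most likely to fail: the route has a single step, so it is the only entry.

Step 1. Several processes could go wrong:
- The pairing of the two radicals is statistical, so part of 1 would be lost to homo-coupling, and the resulting long-chain hydrocarbon could coat and passivate the anode.
- Over-oxidation of the radicals to carbocations would give ethers and alkenes.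
- If the electrolyte were allowed to turn basic, the benzyl ester could exchange with methanol.

Fallback: the approach would change from anodic radical–radical pairing to a chemically selective radical conjugate addition, in which the nonadecyl radical is generated alone and trapped by an electron-poor alkene. Setting out from 1, esterification with N-hydroxyphthalimide (N,N'-diisopropylcarbodiimide, cat. DMAP, CH2Cl2, rt) would give the redox-active ester 1,3-dioxoisoindolin-2-yl icosanoate F1. Reductive decarboxylative Giese addition of F1 to benzyl acrylate (C=CC(=O)OCc1ccccc1; Ni(ClO4)2·6H2O 20 mol %, Zn powder, LiCl, MeCN, rt, then aqueous NH4Cl) would form the same C3–C4 bond without a statistical partner and would come back to the route at 3.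

Further compounds
F1 | step 1 | 1,3-dioxoisoindolin-2-yl icosanoate (N-(icosanoyloxy)phthalimide) | CCCCCCCCCCCCCCCCCCCC(=O)ON1C(=O)c2ccccc2C1=O
A1 | direct plan | octadec-1-ene | CCCCCCCCCCCCCCCCC=C
A2 | direct plan | 9-borabicyclo[3.3.1]nonane (9-BBN) | B1C2CCCC1CCC2
A3 | direct plan | 9-octadecyl-9-borabicyclo[3.3.1]nonane (B-octadecyl-9-BBN) | CCCCCCCCCCCCCCCCCCB1C2CCCC1CCC2
A4 | direct plan | benzyl 4-bromobutanoate | BrCCCC(=O)OCc1ccccc1
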